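The route rests on cutting the C3–C4 bond of the tetralin ring B: C3 (carrying an ester, the future hydroxymethyl carbon) and C4 (the benzylic CH2 on ring A) both stabilise radicals, so this bond can replace a C3–NH–C4 link. The precursor is therefore an ethyl tetrahydro-2-benzazepine-3-carboxylate with the C1 aryl group and the protected C2 hydroxymethyl arm already in place, built by enal arylation, Mannich reaction and reductive amination. In one operation an anomeric amide turns the ring NH into an isodiazene, N2 leaves, and the C3 and C4 radicals couple: the azepine contracts to ring B, C3–C4 forms, and C3 settles trans to C2.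

Key step: step 13

Remarks and assumptions
- Numbering: lignan numbering is used for the tetralin (C1 aryl-bearing, C2 and C3 arm-bearing, C4 = CH2). Ar = 4-(benzyloxy)-3,5-dimethoxyphenyl, PMP = 4-methoxyphenyl, TBDPS = tert-butyldiphenylsilyl. "Anomeric amide" = N-(benzyloxy)-N-(pivaloyloxy)-4-(trifluoromethyl)benzamide, CC(C)(C)C(=O)ON(OCc1ccccc1)C(=O)c1ccc(cc1)C(F)(F)F.
- Assumption: 6-bromovanillin, (triphenylphosphoranylidene)acetaldehyde, the anomeric amide and both antipodes of a chiral bicyclo[2.2.2]octadiene ligand are commercial. The ligand antipode that transfers the aryl group to the Re face of the enal C3 is used, and its identity is to be confirmed by correlation on the first batch.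
- Ring A regiochemistry: in the target, C4 sits para to the phenol oxygen and C1 para to OMe. 6-Bromovanillin has CHO para to OH and Br para to OMe, so its formyl carbon becomes C4 (carried as an acetal) and the enal arm is built at the bromine-bearing carbon. No late aryl-halide functionalisation is then needed.
- The C2 arm is carried as a silyl ether, not as a benzyl ether: the γ-hydroxy α-amino ester would close to a lactone under the strong base of an O-benzylation.
- The Mannich step needs D-proline: L-proline would give the (2S,3S) adduct, which has the wrong configuration at the future C2.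

Step 1
Reactants: 1 2-bromo-4-hydroxy-5-methoxybenzaldehyde (6-bromovanillin)
Product: 2 4-(benzyloxy)-2-bromo-5-methoxybenzaldehyde
Conditions: BnBr, K2CO3, DMF, 25 to 60 °C
Reagents that add atoms: benzyl bromide, BrCc1ccccc1
Why: Williamson etherification of the phenoxide; aldehyde and aryl bromide are inert to carbonate.

Step 2
Reactants: 2 4-(benzyloxy)-2-bromo-5-methoxybenzaldehyde
Product: 3 2-[4-(benzyloxy)-2-bromo-5-methoxyphenyl]-1,3-dioxolane
Conditions: ethylene glycol, p-TsOH (cat.), toluene, reflux, Dean–Stark trap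
Reagents that add atoms: ethylene glycol, OCCO
Why: Acid-catalysed acetalisation with azeotropic removal of water masks the formyl group (the future C4) against the organolithium of step 3 and all later nucleophiles and hydrides.

Step 3
Reactants: 3 2-[4-(benzyloxy)-2-bromo-5-methoxyphenyl]-1,3-dioxolane
Product: 6 5-(benzyloxy)-2-(1,3-dioxolan-2-yl)-4-methoxybenzaldehyde, via aryllithium 4 (not isolated), via lithium aminoalkoxide 5 (not isolated)
Conditions: n-BuLi, THF, −78 °C; DMF, −78 to 0 °C; aq. NH4Cl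
Reagents that add atoms: N,N-dimethylformamide, CN(C)C=O
Why: Bromine–lithium exchange at −78 °C outruns benzylic deprotonation and the aryllithium is formylated by DMF (Bouveault aldehyde synthesis), the mild ammonium chloride quench leaving the dioxolane intact.

Step 4
Reactants: 6 5-(benzyloxy)-2-(1,3-dioxolan-2-yl)-4-methoxybenzaldehyde
Product: 7 (E)-3-[5-(benzyloxy)-2-(1,3-dioxolan-2-yl)-4-methoxyphenyl]prop-2-enal
Conditions: Ph3P=CHCHO, toluene, 80 °C
Reagents that add atoms: (triphenylphosphoranylidene)acetaldehyde, O=CC=P(c1ccccc1)(c1ccccc1)c1ccccc1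
Why: Wittig olefination with the stabilised formylmethylene ylide gives the (E)-enal, and the aryl aldehyde reacts faster than the enal product, which limits a second homologation.

Step 5
Reactants: 8 4-bromo-2,6-dimethoxyphenol
Product: 9 2-(benzyloxy)-5-bromo-1,3-dimethoxybenzene
Conditions: BnBr, K2CO3, DMF, 60 °C
Reagents that add atoms: benzyl bromide, BrCc1ccccc1
Why: Williamson etherification of the hindered but acidic phenol.

Step 6
Reactants: 9 2-(benzyloxy)-5-bromo-1,3-dimethoxybenzene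
Product: 12 [4-(benzyloxy)-3,5-dimethoxyphenyl]boronic acid, via aryllithium 10 (not isolated), via lithium aryltriisopropoxyborate 11 (not isolated)
Conditions: n-BuLi, THF, −78 °C; B(Oi-Pr)3, −78 to 25 °C; 1 M HCl
Reagents that add atoms: triisopropyl borate, CC(C)OB(OC(C)C)OC(C)C; water, O
Why: Bromine–lithium exchange, borylation of the aryllithium and acidic hydrolysis of the ate complex are the standard arylboronic acid synthesis and touch neither ether type.

Step 7
Reactants: 7 (E)-3-[5-(benzyloxy)-2-(1,3-dioxolan-2-yl)-4-methoxyphenyl]prop-2-enal; 12 [4-(benzyloxy)-3,5-dimethoxyphenyl]boronic acid (2 equiv)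
Product: 13 (3S)-3-[5-(benzyloxy)-2-(1,3-dioxolan-2-yl)-4-methoxyphenyl]-3-Ar-propanal
Conditions: [RhCl(C2H4)2]2 (1.5 mol%), chiral 2,5-diarylbicyclo[2.2.2]octa-2,5-diene (3.3 mol%), KOH (0.5 equiv), 1,4-dioxane/H2O 10:1, 50 °C
Reagents that add atoms: none
Why: Hayashi–Miyaura rhodium-catalysed asymmetric 1,4-addition, in which the aryl-rhodium species inserts the enal C=C and the C2-symmetric diene, which also suppresses 1,2-addition, directs aryl transfer to the Re face of C3 and so sets the (S) benzhydryl centre (the future C1).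

Step 8
Reactants: 14 ethyl glyoxylate; 15 p-anisidine
Product: 16 ethyl (E)-2-[(4-methoxyphenyl)imino]acetate
Conditions: MgSO4, CH2Cl2, 25 °C; filtered, concentrated, used crude
Reagents that add atoms: none
Why: Condensation of the reactive aldehyde with the aniline gives the N-aryl α-imino ester, driven by the drying agent.

Step 9
Reactants: 13 (3S)-3-[5-(benzyloxy)-2-(1,3-dioxolan-2-yl)-4-methoxyphenyl]-3-Ar-propanal; 16 ethyl (E)-2-[(4-methoxyphenyl)imino]acetate (1.3 equiv)
Product: 18 ethyl (2R,3R,4S)-4-[5-(benzyloxy)-2-(1,3-dioxolan-2-yl)-4-methoxyphenyl]-4-Ar-3-(hydroxymethyl)-2-[(4-methoxyphenyl)amino]butanoate, via Mannich aldehyde 17 (not isolated)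
Conditions: D-proline (20 mol%), 1,4-dioxane, 25 °C; then EtOH, NaBH4, −20 to 0 °C; cold aq. NH4Cl
Reagents that add atoms: none
Why: Proline-catalysed direct Mannich reaction, in which the (E)-enamine of 13 adds to the imine held by the carboxylic acid of D-proline, so that catalyst control sets C3 (the future C2) as R and C2 as R (syn adduct), and reduction in the same flask removes the epimerisable formyl group at once.

Step 10
Reactants: 18 ethyl (2R,3R,4S)-4-[5-(benzyloxy)-2-(1,3-dioxolan-2-yl)-4-methoxyphenyl]-4-Ar-3-(hydroxymethyl)-2-[(4-methoxyphenyl)amino]butanoate (crude, used at once)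
Product: 19 ethyl (2R,3R,4S)-4-[5-(benzyloxy)-2-(1,3-dioxolan-2-yl)-4-methoxyphenyl]-4-Ar-3-{[(tert-butyldiphenylsilyl)oxy]methyl}-2-[(4-methoxyphenyl)amino]butanoate
Conditions: TBDPSCl, imidazole, CH2Cl2, 0 to 25 °C
Reagents that add atoms: tert-butyl(chloro)diphenylsilane, CC(C)(C)[Si](Cl)(c1ccccc1)c1ccccc1
Why: Imidazole-mediated silylation caps the primary alcohol under conditions too mild for lactonisation onto the ethyl ester, the hindered N-aryl amine stays free, and the acid-robust TBDPS group is chosen to survive step 11.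

Step 11
Reactants: 19 ethyl (2R,3R,4S)-4-[5-(benzyloxy)-2-(1,3-dioxolan-2-yl)-4-methoxyphenyl]-4-Ar-3-{[(tert-butyldiphenylsilyl)oxy]methyl}-2-[(4-methoxyphenyl)amino]butanoate
Product: 21 ethyl (3R,4R,5S)-7-(benzyloxy)-5-Ar-4-{[(tert-butyldiphenylsilyl)oxy]methyl}-8-methoxy-4,5-dihydro-3H-2-benzazepine-3-carboxylate, via amino aldehyde 20 (not isolated)
Conditions: ceric ammonium nitrate (3 equiv), MeCN/H2O 4:1, 0 °C; 1 M HCl, 25 °C; then Na2SO3, NaHCO3 to pH 8, CH2Cl2
Reagents that add atoms: none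
Why: Cerium(IV) oxidative N-dearylation converts the anisidine ring, the most easily oxidised arene present, into a quinone iminium that hydrolyses to the primary amine, the acidic medium hydrolyses the dioxolane, and on neutralisation the amine condenses with the ortho formyl group to the seven-membered cyclic imine without touching a stereocentre.

Step 12
Reactants: 21 ethyl (3R,4R,5S)-7-(benzyloxy)-5-Ar-4-{[(tert-butyldiphenylsilyl)oxy]methyl}-8-methoxy-4,5-dihydro-3H-2-benzazepine-3-carboxylate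
Product: 22 ethyl (3R,4R,5S)-7-(benzyloxy)-5-Ar-4-{[(tert-butyldiphenylsilyl)oxy]methyl}-8-methoxy-2,3,4,5-tetrahydro-1H-2-benzazepine-3-carboxylate
Conditions: NaBH(OAc)3, AcOH, 1,2-dichloroethane, 25 °C
Reagents that add atoms: none
Why: Triacetoxyborohydride reduction of the protonated cyclic aldimine (second half of an intramolecular reductive amination) leaves ester and silyl ether alone and creates no stereocentre, and any epimerisation at C3 through the imine is harmless because step 13 erases that centre.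

Step 13
Reactants: 22 ethyl (3R,4R,5S)-7-(benzyloxy)-5-Ar-4-{[(tert-butyldiphenylsilyl)oxy]methyl}-8-methoxy-2,3,4,5-tetrahydro-1H-2-benzazepine-3-carboxylate
Product: 25 ethyl (2R,3R,4S)-6-(benzyloxy)-4-Ar-3-{[(tert-butyldiphenylsilyl)oxy]methyl}-7-methoxy-1,2,3,4-tetrahydronaphthalene-2-carboxylate (lignan numbering 1S,2R,3R; 1,2-trans-2,3-trans), via N-alkoxy hydrazide 23 (not isolated), via isodiazene 24 (not isolated)
Conditions: anomeric amide (1.5 equiv), THF, 45 °C; crude product then NaOEt (cat.), EtOH, 25 °C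
Reagents that add atoms: none
Why: The ring NH attacks the electrophilic nitrogen of the anomeric amide with loss of pivalate, the N-alkoxy hydrazide 23 expels benzyl 4-(trifluoromethyl)benzoate to give the 1,1-diazene 24, and this loses N2 to leave a 1,6-diradical that is benzylic at C4 and ester-stabilised at C3. The closest known reaction type is the anomeric-amide nitrogen deletion of benzylic secondary amines, including ring contraction of benzo-fused cyclic amines. Ring B closes by radical–radical recombination of the two termini of this diradical (C3–C4 bond, six-membered ring, a 7-to-6 contraction with the ring A–C1–C2 tether intact). The only new stereocentre, C3, is planar in the diradical; it is set on recombination and then by ethoxide equilibration α to the ester, the C2 silyloxymethyl arm directing the ester into the trans, equatorial position. The step needs recombination to outrun disproportionation and β-scission, which is favoured because both radicals are stabilised and held within reach by the tether, while C1 and C2 carry no spin and keep their configuration.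

Step 14
Reactants: 25 ethyl (2R,3R,4S)-6-(benzyloxy)-4-Ar-3-{[(tert-butyldiphenylsilyl)oxy]methyl}-7-methoxy-1,2,3,4-tetrahydronaphthalene-2-carboxylate
Product: 26 [(2R,3R,4S)-6-(benzyloxy)-4-Ar-3-{[(tert-butyldiphenylsilyl)oxy]methyl}-7-methoxy-1,2,3,4-tetrahydronaphthalen-2-yl]methanol
Conditions: LiAlH4, THF, 0 °C; aq. NaOH work-up
Reagents that add atoms: none
Why: Hydride reduction of the ester to the primary alcohol, with benzyl and silyl ethers inert and C3 no longer epimerisable once the carbonyl is gone.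

Step 15
Reactants: 26 [(2R,3R,4S)-6-(benzyloxy)-4-Ar-3-{[(tert-butyldiphenylsilyl)oxy]methyl}-7-methoxy-1,2,3,4-tetrahydronaphthalen-2-yl]methanol
Product: 27 [(1S,2R,3R)-7-(benzyloxy)-1-Ar-6-methoxy-1,2,3,4-tetrahydronaphthalene-2,3-diyl]dimethanol
Conditions: TBAF, THF, 25 °C
Reagents that add atoms: none
Why: Fluoride-induced cleavage of the silyl ether, driven by Si–F bond formation, leaves the aryl benzyl ethers untouched.

Step 16
Reactants: 27 [(1S,2R,3R)-7-(benzyloxy)-1-Ar-6-methoxy-1,2,3,4-tetrahydronaphthalene-2,3-diyl]dimethanol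
Product: 28 5-methoxy-(+)-isolariciresinol, (1S,2R,3R)-1-(4-hydroxy-3,5-dimethoxyphenyl)-2,3-bis(hydroxymethyl)-6-methoxy-1,2,3,4-tetrahydronaphthalen-7-ol
Conditions: H2 (1 atm), 10% Pd/C, MeOH/EtOAc, 25 °C
Reagents that add atoms: none
Why: Palladium-catalysed hydrogenolysis of the two aryl benzyl ethers, with no other reducible group present and no stereocentre involved.

Compound list
1 | 2-bromo-4-hydroxy-5-methoxybenzaldehyde (6-bromovanillin) | COc1cc(C=O)c(Br)cc1O | starting material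
2 | 4-(benzyloxy)-2-bromo-5-methoxybenzaldehyde | COc1cc(C=O)c(Br)cc1OCc1ccccc1 | intermediate
3 | 2-[4-(benzyloxy)-2-bromo-5-methoxyphenyl]-1,3-dioxolane | COc1cc(C2OCCO2)c(Br)cc1OCc1ccccc1 | intermediate
4 | [5-(benzyloxy)-2-(1,3-dioxolan-2-yl)-4-methoxyphenyl]lithium | COc1cc(C2OCCO2)c([Li])cc1OCc1ccccc1 | intermediate (not isolated)
5 | lithium [5-(benzyloxy)-2-(1,3-dioxolan-2-yl)-4-methoxyphenyl](dimethylamino)methanolate | COc1cc(C2OCCO2)c(C([O-])N(C)C)cc1OCc1ccccc1.[Li+] | intermediate (not isolated)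
6 | 5-(benzyloxy)-2-(1,3-dioxolan-2-yl)-4-methoxybenzaldehyde | COc1cc(C2OCCO2)c(C=O)cc1OCc1ccccc1 | intermediate
7 | (E)-3-[5-(benzyloxy)-2-(1,3-dioxolan-2-yl)-4-methoxyphenyl]prop-2-enal | COc1cc(C2OCCO2)c(/C=C/C=O)cc1OCc1ccccc1 | intermediate
8 | 4-bromo-2,6-dimethoxyphenol | COc1cc(Br)cc(OC)c1O | starting material
9 | 2-(benzyloxy)-5-bromo-1,3-dimethoxybenzene | COc1cc(Br)cc(OC)c1OCc1ccccc1 | intermediate
10 | [4-(benzyloxy)-3,5-dimethoxyphenyl]lithium | COc1cc([Li])cc(OC)c1OCc1ccccc1 | intermediate (not isolated)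
11 | lithium [4-(benzyloxy)-3,5-dimethoxyphenyl]tri(propan-2-yloxy)borate | COc1cc([B-](OC(C)C)(OC(C)C)OC(C)C)cc(OC)c1OCc1ccccc1.[Li+] | intermediate (not isolated)
12 | [4-(benzyloxy)-3,5-dimethoxyphenyl]boronic acid | COc1cc(B(O)O)cc(OC)c1OCc1ccccc1 | intermediate
13 | (3S)-3-[5-(benzyloxy)-2-(1,3-dioxolan-2-yl)-4-methoxyphenyl]-3-[4-(benzyloxy)-3,5-dimethoxyphenyl]propanal | COc1cc(C2OCCO2)c(cc1OCc1ccccc1)[C@H](c1cc(OC)c(OCc2ccccc2)c(OC)c1)CC=O | intermediate
14 | ethyl glyoxylate | CCOC(=O)C=O | starting material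
15 | p-anisidine | COc1ccc(N)cc1 | starting material
16 | ethyl (E)-2-[(4-methoxyphenyl)imino]acetate | CCOC(=O)/C=N/c1ccc(OC)cc1 | intermediate
17 | ethyl (2R,3R,4S)-4-[5-(benzyloxy)-2-(1,3-dioxolan-2-yl)-4-methoxyphenyl]-4-[4-(benzyloxy)-3,5-dimethoxyphenyl]-3-formyl-2-[(4-methoxyphenyl)amino]butanoate | COc1cc(C2OCCO2)c(cc1OCc1ccccc1)[C@H](c1cc(OC)c(OCc2ccccc2)c(OC)c1)[C@@H](C=O)[C@H](C(=O)OCC)Nc1ccc(OC)cc1 | intermediate (not isolated)
18 | ethyl (2R,3R,4S)-4-[5-(benzyloxy)-2-(1,3-dioxolan-2-yl)-4-methoxyphenyl]-4-[4-(benzyloxy)-3,5-dimethoxyphenyl]-3-(hydroxymethyl)-2-[(4-methoxyphenyl)amino]butanoate | COc1cc(C2OCCO2)c(cc1OCc1ccccc1)[C@H](c1cc(OC)c(OCc2ccccc2)c(OC)c1)[C@@H](CO)[C@H](C(=O)OCC)Nc1ccc(OC)cc1 | intermediate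
19 | ethyl (2R,3R,4S)-4-[5-(benzyloxy)-2-(1,3-dioxolan-2-yl)-4-methoxyphenyl]-4-[4-(benzyloxy)-3,5-dimethoxyphenyl]-3-{[(tert-butyldiphenylsilyl)oxy]methyl}-2-[(4-methoxyphenyl)amino]butanoate | COc1cc(C2OCCO2)c(cc1OCc1ccccc1)[C@H](c1cc(OC)c(OCc2ccccc2)c(OC)c1)[C@@H](CO[Si](c1ccccc1)(c1ccccc1)C(C)(C)C)[C@H](C(=O)OCC)Nc1ccc(OC)cc1 | intermediate
20 | ethyl (2R,3R,4S)-2-amino-4-[5-(benzyloxy)-2-formyl-4-methoxyphenyl]-4-[4-(benzyloxy)-3,5-dimethoxyphenyl]-3-{[(tert-butyldiphenylsilyl)oxy]methyl}butanoate | COc1cc(C=O)c(cc1OCc1ccccc1)[C@H](c1cc(OC)c(OCc2ccccc2)c(OC)c1)[C@@H](CO[Si](c1ccccc1)(c1ccccc1)C(C)(C)C)[C@H](C(=O)OCC)N | intermediate (not isolated)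
21 | ethyl (3R,4R,5S)-7-(benzyloxy)-5-[4-(benzyloxy)-3,5-dimethoxyphenyl]-4-{[(tert-butyldiphenylsilyl)oxy]methyl}-8-methoxy-4,5-dihydro-3H-2-benzazepine-3-carboxylate | COc1cc2c(cc1OCc1ccccc1)[C@H](c1cc(OC)c(OCc3ccccc3)c(OC)c1)[C@@H](CO[Si](c1ccccc1)(c1ccccc1)C(C)(C)C)[C@H](C(=O)OCC)N=C2 | intermediate
22 | ethyl (3R,4R,5S)-7-(benzyloxy)-5-[4-(benzyloxy)-3,5-dimethoxyphenyl]-4-{[(tert-butyldiphenylsilyl)oxy]methyl}-8-methoxy-2,3,4,5-tetrahydro-1H-2-benzazepine-3-carboxylate | COc1cc2c(cc1OCc1ccccc1)[C@H](c1cc(OC)c(OCc3ccccc3)c(OC)c1)[C@@H](CO[Si](c1ccccc1)(c1ccccc1)C(C)(C)C)[C@H](C(=O)OCC)NC2 | intermediate (precursor of the key step)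
23 | ethyl (3R,4R,5S)-7-(benzyloxy)-2-{(benzyloxy)[4-(trifluoromethyl)benzoyl]amino}-5-[4-(benzyloxy)-3,5-dimethoxyphenyl]-4-{[(tert-butyldiphenylsilyl)oxy]methyl}-8-methoxy-2,3,4,5-tetrahydro-1H-2-benzazepine-3-carboxylate | COc1cc2c(cc1OCc1ccccc1)[C@H](c1cc(OC)c(OCc3ccccc3)c(OC)c1)[C@@H](CO[Si](c1ccccc1)(c1ccccc1)C(C)(C)C)[C@H](C(=O)OCC)N(N(OCc1ccccc1)C(=O)c1ccc(cc1)C(F)(F)F)C2 | intermediate (not isolated)
24 | 1,1-diazene (isodiazene) of 22, ring nitrogen bearing a terminal N | COc1cc2c(cc1OCc1ccccc1)[C@H](c1cc(OC)c(OCc3ccccc3)c(OC)c1)[C@@H](CO[Si](c1ccccc1)(c1ccccc1)C(C)(C)C)[C@H](C(=O)OCC)[N+](=[N-])C2 | intermediate (not isolated)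
25 | ethyl (2R,3R,4S)-6-(benzyloxy)-4-[4-(benzyloxy)-3,5-dimethoxyphenyl]-3-{[(tert-butyldiphenylsilyl)oxy]methyl}-7-methoxy-1,2,3,4-tetrahydronaphthalene-2-carboxylate | COc1cc2c(cc1OCc1ccccc1)[C@H](c1cc(OC)c(OCc3ccccc3)c(OC)c1)[C@@H](CO[Si](c1ccccc1)(c1ccccc1)C(C)(C)C)[C@H](C(=O)OCC)C2 | intermediate (product of the key step)
26 | [(2R,3R,4S)-6-(benzyloxy)-4-[4-(benzyloxy)-3,5-dimethoxyphenyl]-3-{[(tert-butyldiphenylsilyl)oxy]methyl}-7-methoxy-1,2,3,4-tetrahydronaphthalen-2-yl]methanol | COc1cc2c(cc1OCc1ccccc1)[C@H](c1cc(OC)c(OCc3ccccc3)c(OC)c1)[C@@H](CO[Si](c1ccccc1)(c1ccccc1)C(C)(C)C)[C@H](CO)C2 | intermediate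
27 | [(1S,2R,3R)-7-(benzyloxy)-1-[4-(benzyloxy)-3,5-dimethoxyphenyl]-6-methoxy-1,2,3,4-tetrahydronaphthalene-2,3-diyl]dimethanol | COc1cc2c(cc1OCc1ccccc1)[C@H](c1cc(OC)c(OCc3ccccc3)c(OC)c1)[C@@H](CO)[C@H](CO)C2 | intermediate
28 | 5-methoxy-(+)-isolariciresinol | COc1cc2c(cc1O)[C@H](c1cc(OC)c(O)c(OC)c1)[C@@H](CO)[C@H](CO)C2 | target

Total step count: 16. Longest linear sequence: 13 steps (1 → 2 → 3 → 6 → 7 → 13 → 18 → 19 → 21 → 22 → 25 → 26 → 27 → 28).

Steps most likely to fail

Step 13. The hindered, weakly nucleophilic α-amino-ester nitrogen may attack the bulky anomeric amide too slowly, so that the reagent decays before N-amination. Once the diradical forms, disproportionation or β-scission may also compete with ring closure. The fallback sets out from 22 and returns at 25, and reaches the same isodiazene with small reagents in separate, classical operations. Nitrosation of 22 with tert-butyl nitrite in CH2Cl2 should give the N-nitrosamine F1. Zinc in acetic acid should reduce it to the N-aminobenzazepine F2. Oxidation of this 1,1-disubstituted hydrazine with yellow mercuric oxide in ethanol generates isodiazene 24, which loses N2 to give 25 after the same ethoxide equilibration.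

Step 7. The ortho-acetal on the enal may slow the insertion into the aryl–rhodium bond, so that protodeboronation or 1,2-addition takes over, or facial discrimination may be insufficient. The fallback sets out from 6 and returns at 13, and replaces catalysis by an oxazolidinone auxiliary. Horner–Wadsworth–Emmons reaction of 6 with diethyl {2-oxo-2-[(4R)-2-oxo-4-phenyl-1,3-oxazolidin-3-yl]ethyl}phosphonate (LiCl, i-Pr2NEt, MeCN) should give the N-enoyl oxazolidinone F3. The aryl Grignard reagent from 9 (Mg, THF) with CuBr·SMe2 at −40 °C should add anti to the phenyl group of the chelated imide, that is to the Re face of C3, to give the conjugate adduct F4. LiBH4 in wet THF cleaves the auxiliary to the primary alcohol F5, and Dess–Martin periodinane oxidation gives 13.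

Step 9. Facial selectivity at the enamine carbon may erode if the existing benzhydryl centre opposes the catalyst, the α-formyl centre may epimerise before reduction, and the hydroxy ester may lactonise. The fallback sets out from 17 and returns at 27. It carries the C2 arm at the ester oxidation level, so that C2 as well as C3 is corrected by equilibration in the tetralin. The crude Mannich aldehyde 17 (borohydride omitted) is oxidised under Pinnick conditions (NaClO2, NaH2PO4, 2-methyl-2-butene, t-BuOH/H2O) to the acid F6 and esterified (EtI, K2CO3, DMF) to the diethyl aminosuccinate F7. The conditions of steps 11 and 12 then give the cyclic imine diester F8 and the benzazepine diester F9. Nitrogen deletion as in step 13, followed by NaOEt in EtOH, should converge on the all-trans tetralin diester F10, and LiAlH4 reduces both esters to diol 27. This fallback also omits the silylation and the fluoride step.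

Further compounds
F1 | step 13 | ethyl (3R,4R,5S)-7-(benzyloxy)-5-Ar-4-{[(tert-butyldiphenylsilyl)oxy]methyl}-8-methoxy-2-nitroso-2,3,4,5-tetrahydro-1H-2-benzazepine-3-carboxylate | COc1cc2c(cc1OCc1ccccc1)[C@H](c1cc(OC)c(OCc3ccccc3)c(OC)c1)[C@@H](CO[Si](c1ccccc1)(c1ccccc1)C(C)(C)C)[C@H](C(=O)OCC)N(N=O)C2
F2 | step 13 | ethyl (3R,4R,5S)-2-amino-7-(benzyloxy)-5-Ar-4-{[(tert-butyldiphenylsilyl)oxy]methyl}-8-methoxy-2,3,4,5-tetrahydro-1H-2-benzazepine-3-carboxylate | COc1cc2c(cc1OCc1ccccc1)[C@H](c1cc(OC)c(OCc3ccccc3)c(OC)c1)[C@@H](CO[Si](c1ccccc1)(c1ccccc1)C(C)(C)C)[C@H](C(=O)OCC)N(N)C2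
F3 | step 7 | (4R)-3-{(2E)-3-[5-(benzyloxy)-2-(1,3-dioxolan-2-yl)-4-methoxyphenyl]prop-2-enoyl}-4-phenyl-1,3-oxazolidin-2-one | COc1cc(C2OCCO2)c(/C=C/C(=O)N2C(=O)OC[C@H]2c2ccccc2)cc1OCc1ccccc1
F4 | step 7 | (4R)-3-{(3S)-3-[5-(benzyloxy)-2-(1,3-dioxolan-2-yl)-4-methoxyphenyl]-3-Ar-propanoyl}-4-phenyl-1,3-oxazolidin-2-one | COc1cc(C2OCCO2)c(cc1OCc1ccccc1)[C@H](c1cc(OC)c(OCc2ccccc2)c(OC)c1)CC(=O)N1C(=O)OC[C@H]1c1ccccc1
F5 | step 7 | (3S)-3-[5-(benzyloxy)-2-(1,3-dioxolan-2-yl)-4-methoxyphenyl]-3-Ar-propan-1-ol | COc1cc(C2OCCO2)c(cc1OCc1ccccc1)[C@H](c1cc(OC)c(OCc2ccccc2)c(OC)c1)CCO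
F6 | step 9 | 2-{(S)-[5-(benzyloxy)-2-(1,3-dioxolan-2-yl)-4-methoxyphenyl](Ar)methyl}-4-ethoxy-3-[(4-methoxyphenyl)amino]-4-oxobutanoic acid (C2/C3 epimers) | COc1cc(C2OCCO2)c(cc1OCc1ccccc1)[C@H](c1cc(OC)c(OCc2ccccc2)c(OC)c1)C(C(=O)O)C(C(=O)OCC)Nc1ccc(OC)cc1
F7 | step 9 | diethyl 2-{(S)-[5-(benzyloxy)-2-(1,3-dioxolan-2-yl)-4-methoxyphenyl](Ar)methyl}-3-[(4-methoxyphenyl)amino]butanedioate (C2/C3 epimers) | COc1cc(C2OCCO2)c(cc1OCc1ccccc1)[C@H](c1cc(OC)c(OCc2ccccc2)c(OC)c1)C(C(=O)OCC)C(C(=O)OCC)Nc1ccc(OC)cc1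
F8 | step 9 | diethyl (5S)-7-(benzyloxy)-5-Ar-8-methoxy-4,5-dihydro-3H-2-benzazepine-3,4-dicarboxylate (C3/C4 epimers) | COc1cc2c(cc1OCc1ccccc1)[C@H](c1cc(OC)c(OCc3ccccc3)c(OC)c1)C(C(=O)OCC)C(C(=O)OCC)N=C2
F9 | step 9 | diethyl (5S)-7-(benzyloxy)-5-Ar-8-methoxy-2,3,4,5-tetrahydro-1H-2-benzazepine-3,4-dicarboxylate (C3/C4 epimers) | COc1cc2c(cc1OCc1ccccc1)[C@H](c1cc(OC)c(OCc3ccccc3)c(OC)c1)C(C(=O)OCC)C(C(=O)OCC)NC2
F10 | step 9 | diethyl (1S,2R,3R)-7-(benzyloxy)-1-Ar-6-methoxy-1,2,3,4-tetrahydronaphthalene-2,3-dicarboxylate | COc1cc2c(cc1OCc1ccccc1)[C@H](c1cc(OC)c(OCc3ccccc3)c(OC)c1)[C@@H](C(=O)OCC)[C@H](C(=O)OCC)C2
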